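This flask is slow, and in a slow flask a small leak has hours to work: the red run stands at 26.7 % of product after 10.0 h, and the new flasks run twice as long.

| setting | red | teal | alpha | zeta | gamma | theta | beta |
|---|---|---|---|---|---|---|---|
| starting material | 0.10 M | 0.10 M | 0.10 M | 0.10 M | 0.10 M | 0.10 M | 0.10 M |
| partner | 0.095 M | 0.095 M | 0.0950 M | 0.0950 M | 0.0950 M | 0.0950 M | 0.0950 M |
| capture agent | 0.010 M | 0.010 M | 0.0100 M | 0.0100 M | 0.0100 M | 0.0100 M | 0.0100 M |
| protic impurity | 0.0035 M | 0.070 M | 0.00300 M | 0.00600 M | 0.0120 M | 0.0250 M | 0.0500 M |
| remark | run made earlier | run made earlier |  |  |  |  |  |
| time |  |  | 20 h | 20 h | 20 h | 20 h | 20 h |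

- red (time / h: product / %): 0.833: 0; 2.00: 2.2; 4.00: 9.5; 10.0: 26.7
- teal (time / h: product / %): 0.833: 0.5; 2.00: 2.3; 4.00: 9.3; 10.0: 23.9

(standard deviation of a reading: 0.5 percentage points)

- "hardly changes" means that all values lie within two and a half points (for a concentration: within two and a half percent of the largest)

- amount of product at the end, in percent of the starting material charged for alpha, zeta, gamma, theta, beta, in this order
- the shape of the row from first to last (falls, then rises / rises all the way / falls all the way / hardly changes / rises, then falls)

Two chemists stand at the board with these two runs. The first sees two curves that nearly overlay across a wide range of impurity, and she calls it a brake: in her words, “the impurity acts as a mild brake”. Her forecast for alpha to beta is 43.5 %, 43.4 %, 43.1 %, 42.6 % and 41.7 %, so the shape is "hardly changes".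

The second sees a leak, which costs product per hour as well as per molar of impurity. Red stands above teal by 2.8 percentage points at 10.0 h. She divides that gap by the difference in impurity and by the hours and gets 0.0421 M⁻¹ h⁻¹. This is the impurity toll: the fraction of the starting material charged that fails to appear as product, per molar of impurity and per hour.

It is a reading, and it rests on one gap, whose scatter is 0.71 points. The gap of 0.2 points at 4.00 h is smaller than that scatter.

The first answers that, at 10.0 h, the impurity span of the new row costs 2 points, which is within the margin. The second replies that the row is read at 20 h. There her toll gives a drop from alpha to beta of 4 points, more than the forecast's 1.8 points and beyond the 2.5 points of "hardly changes". Her own answer therefore differs from the forecast: the row falls all the way.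

The simulation gives 46.3 %, 46.1 %, 45.6 %, 44.7 % and 43.0 %, and the shape is "falls all the way".

    starting material + protic impurity → quenched substrate (k = 0.220 M⁻¹ h⁻¹)
    open intermediate + second intermediate → product (k = 16.0 M⁻¹ h⁻¹)
    starting material ⇌ open intermediate (K = 2.30, k = 0.0340 h⁻¹)
    second intermediate + capture agent → trapped intermediate (k = 0.150 M⁻¹ h⁻¹)
    partner → second intermediate (k = 0.310 h⁻¹)

The toll's 4 points stands against a drop of 3.3 points from alpha to beta. For theta against alpha it gives 1.9 points and the flask gives 1.6 points, which is within the 2.5 points of "hardly changes", so the forecast's shape would have been right for a row ending at theta. In alpha the partner went first, with 46 % of its step's turnover behind it by 2.00 h and 4.50 % of its charge left at 10.0 h. From then on starting material opened through the rate-limiting step, with a forward half-life of 20 h against 0.92 h for open intermediate meeting second intermediate at 20.0 h, while quenched substrate reached 0.820 % in alpha and 12.7 % in beta at 20.0 h.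

(The readings were generated by integration for substances that don't exist.)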